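Remark on the chemistry: locants follow the naphthoquinone (C1=O, C2–NH2, C3–H, C4=O, C5 acyl, C6–OH, C7–Me, C8–H; ring A = quinone ring, ring B = benzenoid ring) and the side chain is numbered C1′ (CO2H) to C7′ (ketone). The SMILES is read as (2′R,3′S,4′R,5′E), an all-syn Me/OH/Me triad.

## The problem

The target is a 2-amino-1,4-naphthoquinone whose ring B carries four different groups in a row: the enoyl ketone at C5, OH at C6, Me at C7 and H at C8. The C5–C7′ bond is the most hindered bond in the molecule, since the ketone is wedged between the peri carbonyl C4 and the C6 hydroxyl. The amino group must sit at C2, next to the carbonyl (C1) remote from the acyl group; C2 and C3 differ only through what ring B transmits. The side chain holds an E-trisubstituted enone and a pseudo-meso syn,syn triad C2′–C3′–C4′. C2′ and C3′ can be set together, and C3′ can then control C4′. The β-hydroxy acid (retro-aldol, elimination), the γ-centre C4′ of the enone (epimerisation), the o-hydroxyaryl enone (oxa-Michael closure to a chromanone) and the aminoquinone (hydrolysis, reduction) rule out strong base, reductants and hard nucleophiles late in the route.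

The feature that makes the key step possible is this: the ring B edge C5(acyl)–C6(OH)–C7(Me)–C8(H) is, atom for atom, C3–C4–C5–C6 of a 3-acyl-4-hydroxy-5-methyl-2-pyrone. The remaining ring B bond C4a–C8a is flanked by C4 and C1, which carry the same oxygen function, so it can be the triple bond of the symmetric 3,6-dimethoxybenzyne. Ring B can therefore be made from a pyrone by [4+2] addition and loss of CO2 with no regiochemical question, and with the hindered ketone already in place as the C3-acyl group of the pyrone.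

## Retrosynthesis

**32 ⇒ 30 (C2–N).** The C2–N bond is cut last. Carrying nitrogen earlier would make the ring A aryne unsymmetrical, with both triple-bond carbons still flanked by alkoxy groups and no bias, and an N–H would add to the aryne. Precursor 30 has no ring A regiochemistry. The forward amination must choose C2 over C3: O6 is para to C8a and donates into C1=O, so C4=O remains the activating carbonyl and its β-carbon is C2.

**30 ⇒ 29 ⇒ 28 (oxidation level and protecting groups).** The quinone oxygens are carried as the methyl ethers of 28. O6, O3′ and the acid are carried as MOM ether, TBS ether and 4-methoxybenzyl ester, all acid-labile. The forward order is oxidation with (NH4)2Ce(NO3)6 to 29, then one acidolysis to 30, so any protecting-group loss during the oxidation is harmless.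

**28 ⇒ 25 + 26 (bonds C4a–C5 and C8–C8a; CO2 restored across C5/C8).** This is the key cut. Cutting C5–C7′ instead leaves a fully substituted naphthalene to be made and the most hindered bond to be formed last. Cutting ring A instead needs a hexasubstituted benzene. Here 25 is a monocyclic pyrone and aryne 26 comes from the trisubstituted benzene 24. The forward reaction must add an aryne to a diene terminus (C3) that bears the acyl group, and must tolerate the enone, silyl ether and ester.

**25 ⇒ 17 + 9 (C5′=C6′).** A Horner–Wadsworth–Emmons cut between the pyrone ketophosphonate 17 and aldehyde 9. The neighbouring cut, acylating the pyrone with the complete enoic acid, needs two differentiated carboxyl groups and three more linear steps. The forward step must be E-selective and must not epimerise C4′.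

**17 ⇒ 16 ⇒ 13 + 14; 13 ⇒ 10 + 11 (pyrone C3–C7′ and the pyrone ring).** The C3–acyl bond is made as an O-to-C acyl shift on 4-hydroxy-5-methyl-2-pyrone 13 with phosphono acid 14, through O-ester 15. The C5 methyl blocks the only other nucleophilic carbon. Pyrone 13 comes from formylation of the dianion of keto ester 10 with methyl formate 11 and lactonisation of 12. O-Alkylation of 16 gives 17.

**9 ⇒ 8 ⇒ 6 ⇒ 5 ⇒ 4 ⇒ 1 + 2 (C4′–H/C5′–O, then C2′–C3′).** Aldehyde 9 comes from alcohol 8, which comes from syn-selective hydroboration (through boronate 7) of the isopropenyl group of 6. Alkene 6 comes from the aldol of imide 1 (through enolate 3) with methacrolein 2, through 4 and 5. One auxiliary-controlled event sets C2′ and C3′, and C3′ relays to C4′. The alternative aldol with a protected 3-hydroxy-2-methylpropanal needs that aldehyde made first and an extra deprotection.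

**24 ⇒ 22 ⇒ 19 ⇒ 18 (C–Si and O–Tf).** The aryne precursor comes from 2,5-dimethoxyphenol 18 by carbamate-directed ortho-silylation (19, 20, 21, 22), then carbamate cleavage to phenol 23 and triflation. Fluoride converts 24 into 26.

## Roads not taken

**Alternative 1:** the most obvious cut is C5–C7′ by aryl-metal acylation: bromine–lithium exchange on 5-bromo-1,4-dimethoxy-6-(methoxymethoxy)-7-methylnaphthalene A1 and addition to the side-chain Weinreb amide A2. A1 needs ring B assembled by stepwise substitution with a C5/C8 halogenation question. The nucleophile is a doubly ortho-substituted, peri-hindered aryllithium attacking a hindered amide that also has an enone and an acidic γ-hydrogen. The chosen plan makes the same bond as an acyl shift on a pyrone before the arene exists.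

**Alternative 2:** the same two ring B bonds can be cut the classical way, as a quinone Diels–Alder reaction of bromoquinone carbamate A3 with the acyclic 2-silyloxydiene A4, followed by loss of HBr and tautomerisation. A4 needs regio- and geometry-defined enolisation of a cross-conjugated diketone that carries the whole side chain. Two independent orientation questions arise (Br/N on the quinone, acyl terminus of the diene), and an acyl-substituted diene terminus is poorly matched to a quinone. The pyrone locks the diene s-cis and the symmetric aryne removes the orientation question.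

**Alternative 3:** C5–C7′ can also be cut as a Fries rearrangement: esterification of naphthol A5 with enoic acid A6 to aryl ester A7, then Lewis-acid or photochemical acyl migration to C5 (C7 is blocked). A5 needs its own synthesis. Lewis acids would close the o-hydroxyaryl enone to a chromanone and strip the silyl ether, and light would scramble the alkene geometry. Migration into the peri-hindered position is slow. On the pyrone the same shift needs only DMAP at mild temperature.

Key step: step 13

## Route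

Step 1
Reactants: 1 (R)-4-benzyl-3-propanoyl-1,3-oxazolidin-2-one; 2 methacrolein
Product: 4 (4R)-4-benzyl-3-[(2R,3R)-3-hydroxy-2,4-dimethylpent-4-enoyl]-1,3-oxazolidin-2-one, via dibutylboron Z-enolate 3 (not isolated)
Conditions: Bu2BOTf, i-Pr2NEt, CH2Cl2, 0 °C; 2, −78 → 0 °C; then H2O2, MeOH, pH 7 buffer
Reagents that add atoms: none
Why: Evans syn-aldol reaction: the Z-boron enolate reacts through a closed chair transition state and the benzyl group of the (R)-auxiliary shields one enolate face, which should set C2′ and C3′ as the 2R,3R syn adduct.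

Step 2
Reactants: 4 aldol adduct
Product: 5 (4R)-4-benzyl-3-[(2R,3R)-3-(tert-butyldimethylsilyloxy)-2,4-dimethylpent-4-enoyl]-1,3-oxazolidin-2-one
Conditions: TBSOTf, 2,6-lutidine, CH2Cl2, 0 °C
Reagents that add atoms: tert-butyldimethylsilyl trifluoromethanesulfonate, CC(C)(C)[Si](C)(C)OS(=O)(=O)C(F)(F)F
Why: Silylation of a hindered secondary alcohol with a silyl triflate; the silyl ether blocks retro-aldol cleavage and is the control element for step 4.

Step 3
Reactants: 5 silyl ether imide
Product: 6 4-methoxybenzyl (2R,3R)-3-(tert-butyldimethylsilyloxy)-2,4-dimethylpent-4-enoate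
Conditions: 4-methoxybenzyl alcohol, n-BuLi, THF, −78 → 0 °C
Reagents that add atoms: 4-methoxybenzyl alcohol, COc1ccc(CO)cc1
Why: Transesterification of an N-acyloxazolidinone with a lithium alkoxide (attack at the exocyclic carbonyl) should give the acid-labile ester directly; low temperature protects C2′.

Step 4
Reactants: 6 alkene ester
Product: 8 4-methoxybenzyl (2R,3S,4R)-3-(tert-butyldimethylsilyloxy)-5-hydroxy-2,4-dimethylpentanoate, via catechol boronate 7 (not isolated)
Conditions: catecholborane, RhCl(PPh3)3 (3 mol %), THF, 20 °C; then 30% H2O2, aq NaHCO3, 0 → 20 °C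
Reagents that add atoms: hydrogen peroxide, OO
Why: Rhodium-catalysed hydroboration of a 1,1-disubstituted allylic silyl ether puts boron on the CH2 terminus and hydrogen on C4′, leaving the C4′ methyl syn to the silyloxy group, the opposite sense to uncatalysed dialkylboranes. C4′ is thus set by 1,2-induction from C3′, and oxidation of the C–B bond proceeds with retention.

Step 5
Reactants: 8 primary alcohol
Product: 9 4-methoxybenzyl (2R,3S,4S)-3-(tert-butyldimethylsilyloxy)-2,4-dimethyl-5-oxopentanoate
Conditions: Dess–Martin periodinane, pyridine, CH2Cl2, 0 → 20 °C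
Reagents that add atoms: none
Why: Dess–Martin oxidation under buffered, non-basic conditions should give the α-branched aldehyde without epimerisation at C4′ (the descriptor changes only through priorities).

Step 6
Reactants: 10 methyl 3-oxopentanoate; 11 methyl formate
Product: 13 4-hydroxy-5-methyl-2H-pyran-2-one, via methyl 5-hydroxy-4-methyl-3-oxopent-4-enoate 12 (not isolated)
Conditions: LDA (2.2 equiv), THF, −78 → 0 °C; 11, −78 → 20 °C; 1 M HCl; then DBU (cat.), PhMe, 80 °C
Reagents that add atoms: none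
Why: The dianion of a β-keto ester is acylated at its γ-carbon by the formate (Claisen-type acylation); the hydroxymethylene ketone then lactonises onto the ester to give the 4-hydroxy-2-pyrone.

Step 7
Reactants: 13 4-hydroxy-5-methyl-2H-pyran-2-one; 14 2-(diethoxyphosphoryl)propanoic acid
Product: 16 diethyl [1-(4-hydroxy-5-methyl-2-oxo-2H-pyran-3-yl)-1-oxopropan-2-yl]phosphonate (racemic), via O-acyl pyrone 15 (not isolated)
Conditions: DCC, DMAP, PhMe, 20 → 50 °C
Reagents that add atoms: none
Why: Carbodiimide O-acylation of the 4-hydroxyl followed by a DMAP-mediated 1,3 O-to-C acyl shift (Fries-type), a known way to 3-acyl-4-hydroxy-2-pyrones. C3 is the only free nucleophilic carbon because C5 carries the methyl group.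

Step 8
Reactants: 16 acyl pyrone
Product: 17 diethyl {1-[4-(methoxymethoxy)-5-methyl-2-oxo-2H-pyran-3-yl]-1-oxopropan-2-yl}phosphonate
Conditions: MOMCl, i-Pr2NEt, CH2Cl2, 0 °C
Reagents that add atoms: chloromethyl methyl ether, COCCl
Why: O-Alkylation of the acidic ring enol with a hard electrophile; this removes the proton that would otherwise stop the olefination and add to the aryne, and gives a group that falls off in acid.

Step 9
Reactants: 18 2,5-dimethoxyphenol
Product: 19 2,5-dimethoxyphenyl N-(propan-2-yl)carbamate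
Conditions: i-PrNCO, Et3N (cat.), CH2Cl2, 20 °C
Reagents that add atoms: isopropyl isocyanate, CC(C)N=C=O
Why: Addition of the phenol to the isocyanate installs a carbamate that directs metalation and is later removable under mild base.

Step 10
Reactants: 19 aryl carbamate
Product: 22 3,6-dimethoxy-2-(trimethylsilyl)phenyl N-(propan-2-yl)carbamate, via N-silyl carbamate 20 (not isolated), via N-silyl C-silyl carbamate 21 (not isolated)
Conditions: TBSOTf, TMEDA, Et2O, 0 → 20 °C; n-BuLi, TMEDA, −78 °C; TMSCl, −78 → 20 °C; aq NaHSO4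
Reagents that add atoms: chlorotrimethylsilane, C[Si](C)(C)Cl
Why: Directed ortho-metalation after transient N-silylation: lithiation should occur at the one position lying between the carbamate and a methoxy group, and the silyl chloride quench gives the C-silane; the N–Si bond is hydrolysed on work-up.

Step 11
Reactants: 22 ortho-silyl carbamate
Product: 24 3,6-dimethoxy-2-(trimethylsilyl)phenyl trifluoromethanesulfonate, via 3,6-dimethoxy-2-(trimethylsilyl)phenol 23 (not isolated)
Conditions: DBU, Et2NH, MeCN, 40 °C; then PhNTf2, 20 °C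
Reagents that add atoms: N-phenylbis(trifluoromethanesulfonimide), O=S(=O)(N(c1ccccc1)S(=O)(=O)C(F)(F)F)C(F)(F)F
Why: Base-induced E1cB loss of isopropyl isocyanate (trapped by diethylamine as a urea) frees the phenoxide, which is triflated in the same flask to the 2-silylaryl triflate.

Step 12
Reactants: 17 pyrone ketophosphonate; 9 aldehyde
Product: 25 4-methoxybenzyl (2R,3S,4R,5E)-3-(tert-butyldimethylsilyloxy)-7-[4-(methoxymethoxy)-5-methyl-2-oxo-2H-pyran-3-yl]-2,4,6-trimethyl-7-oxohept-5-enoate
Conditions: LiCl, i-Pr2NEt, MeCN, 20 °C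
Reagents that add atoms: none
Why: Horner–Wadsworth–Emmons olefination under lithium chloride/amine conditions: the lithium-chelated ketophosphonate anion adds reversibly and should eliminate to the more stable E-enone, while the weak amine base leaves C4′ of the aldehyde untouched.

Step 13
Reactants: 25 acyl pyrone enone; 24 2-silylaryl triflate
Product: 28 4-methoxybenzyl (2R,3S,4R,5E)-3-(tert-butyldimethylsilyloxy)-7-[5,8-dimethoxy-2-(methoxymethoxy)-3-methylnaphthalen-1-yl]-2,4,6-trimethyl-7-oxohept-5-enoate, via 3,6-dimethoxybenzyne 26 (not isolated), via bridged lactone cycloadduct 27 (not isolated)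
Conditions: 24 (2 equiv), CsF, MeCN, 20 → 50 °C
Reagents that add atoms: none
Why: Fluoride attacks silicon in 24 and expels triflate to give aryne 26, which is trapped in a concerted, asynchronous [4+2] cycloaddition by the diene C3=C4–C5=C6 held s-cis in the pyrone ring of 25. Ring B is closed in this event as a six-membered carbocycle by suprafacial [π4s+π2s] addition (bonds C4a–C5 and C8–C8a), giving bridged lactone 27, and a retro-[4+2] loss of CO2 aromatises it to 28. The closest known reaction type is the cycloaddition of benzyne with 2-pyrones, which gives naphthalenes after decarboxylation. No lasting stereocentre is formed: the two bridgehead centres of 27 are erased on aromatisation, so both diastereomers of 27 converge on 28. Regioselectivity is not needed, because the two methoxy groups beside the triple bond of 26 are identical and both orientations of the pyrone give the same naphthalene; the methoxy groups also raise the electrophilicity of the aryne by induction. Site selectivity is needed between the pyrone diene and the side-chain enone: the enone is trisubstituted, electron-poor and not held as a cyclic diene, so ene or [2+2] capture should be slow next to the [4+2] reaction. The substrate has no O–H or N–H that could add to the aryne, and the weakly basic CsF/MeCN medium should leave C4′ and C2′ alone. The step turns the C3-acyl group of the pyrone into the hindered C5 ketone without any bond being made to a crowded arene.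

Step 14
Reactants: 28 dimethoxynaphthalene
Product: 29 4-methoxybenzyl (2R,3S,4R,5E)-3-(tert-butyldimethylsilyloxy)-7-[2-(methoxymethoxy)-3-methyl-5,8-dioxo-5,8-dihydronaphthalen-1-yl]-2,4,6-trimethyl-7-oxohept-5-enoate
Conditions: (NH4)2Ce(NO3)6 (2.5 equiv), MeCN/H2O, 0 °C
Reagents that add atoms: water, O
Why: Oxidative demethylation of a 1,4-dimethoxyarene by single-electron oxidation, water attack and loss of methanol; ring A is by far the most electron-rich arene. Any acid-labile group lost here would be lost in step 15 anyway.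

Step 15
Reactants: 29 protected naphthoquinone
Product: 30 (2R,3S,4R,5E)-3-hydroxy-7-(2-hydroxy-3-methyl-5,8-dioxo-5,8-dihydronaphthalen-1-yl)-2,4,6-trimethyl-7-oxohept-5-enoic acid
Conditions: TFA/CH2Cl2/H2O (10:10:1), anisole, 0 → 20 °C
Reagents that add atoms: none
Why: One acidolysis should remove all three groups: the 4-methoxybenzyl ester by benzylic cation loss (trapped by anisole), the aryl MOM acetal and the silyl ether by hydrolysis. The absence of base avoids retro-aldol cleavage and C4′ epimerisation.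

Step 16
Reactants: 30 hydroxynaphthoquinone acid
Product: 32 (2R,3S,4R,5E)-7-(6-amino-2-hydroxy-3-methyl-5,8-dioxo-5,8-dihydronaphthalen-1-yl)-3-hydroxy-2,4,6-trimethyl-7-oxohept-5-enoic acid (target), via 2-azidohydroquinone 31 (not isolated)
Conditions: NaN3, AcOH, THF/H2O (pH about 6), 20 → 40 °C
Reagents that add atoms: sodium azide, [Na+].[N-]=[N+]=[N-]
Why: Conjugate addition of azide to the quinone gives an azidohydroquinone, which undergoes the known internal redox reaction with loss of N2 to the aminoquinone. O6 (largely as the phenoxide) is para to C8a and donates into C1=O, so C4=O stays the activating carbonyl and azide should add at its β-carbon C2; the side-chain enone is hindered and far less electrophilic.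

## Compound list

1 | (R)-4-benzyl-3-propanoyl-1,3-oxazolidin-2-one | CCC(=O)N1[C@H](Cc2ccccc2)COC1=O | starting material
2 | methacrolein | CC(=C)C=O | starting material
3 | dibutylboron Z-enolate of 1 | C/C=C(\OB(CCCC)CCCC)N1[C@H](Cc2ccccc2)COC1=O | intermediate
4 | (4R)-4-benzyl-3-[(2R,3R)-3-hydroxy-2,4-dimethylpent-4-enoyl]-1,3-oxazolidin-2-one | C=C(C)[C@H](O)[C@@H](C)C(=O)N1[C@H](Cc2ccccc2)COC1=O | intermediate
5 | (4R)-4-benzyl-3-[(2R,3R)-3-(tert-butyldimethylsilyloxy)-2,4-dimethylpent-4-enoyl]-1,3-oxazolidin-2-one | C=C(C)[C@H](O[Si](C)(C)C(C)(C)C)[C@@H](C)C(=O)N1[C@H](Cc2ccccc2)COC1=O | intermediate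
6 | 4-methoxybenzyl (2R,3R)-3-(tert-butyldimethylsilyloxy)-2,4-dimethylpent-4-enoate | C=C(C)[C@H](O[Si](C)(C)C(C)(C)C)[C@@H](C)C(=O)OCc1ccc(OC)cc1 | intermediate
7 | 4-methoxybenzyl (2R,3S,4R)-5-(1,3,2-benzodioxaborol-2-yl)-3-(tert-butyldimethylsilyloxy)-2,4-dimethylpentanoate | c1ccc2OB(C[C@@H](C)[C@H](O[Si](C)(C)C(C)(C)C)[C@@H](C)C(=O)OCc3ccc(OC)cc3)Oc2c1 | intermediate
8 | 4-methoxybenzyl (2R,3S,4R)-3-(tert-butyldimethylsilyloxy)-5-hydroxy-2,4-dimethylpentanoate | OC[C@@H](C)[C@H](O[Si](C)(C)C(C)(C)C)[C@@H](C)C(=O)OCc1ccc(OC)cc1 | intermediate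
9 | 4-methoxybenzyl (2R,3S,4S)-3-(tert-butyldimethylsilyloxy)-2,4-dimethyl-5-oxopentanoate | O=C[C@@H](C)[C@H](O[Si](C)(C)C(C)(C)C)[C@@H](C)C(=O)OCc1ccc(OC)cc1 | intermediate
10 | methyl 3-oxopentanoate | CCC(=O)CC(=O)OC | starting material
11 | methyl formate | COC=O | starting material
12 | methyl 5-hydroxy-4-methyl-3-oxopent-4-enoate | COC(=O)CC(=O)C(C)=CO | intermediate
13 | 4-hydroxy-5-methyl-2H-pyran-2-one | CC1=COC(=O)C=C1O | intermediate
14 | 2-(diethoxyphosphoryl)propanoic acid | CCOP(=O)(OCC)C(C)C(=O)O | starting material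
15 | 5-methyl-2-oxo-2H-pyran-4-yl 2-(diethoxyphosphoryl)propanoate | CCOP(=O)(OCC)C(C)C(=O)OC1=CC(=O)OC=C1C | intermediate
16 | diethyl [1-(4-hydroxy-5-methyl-2-oxo-2H-pyran-3-yl)-1-oxopropan-2-yl]phosphonate | CCOP(=O)(OCC)C(C)C(=O)C1=C(O)C(C)=COC1=O | intermediate
17 | diethyl {1-[4-(methoxymethoxy)-5-methyl-2-oxo-2H-pyran-3-yl]-1-oxopropan-2-yl}phosphonate | CCOP(=O)(OCC)C(C)C(=O)C1=C(OCOC)C(C)=COC1=O | intermediate
18 | 2,5-dimethoxyphenol | COc1ccc(OC)c(O)c1 | starting material
19 | 2,5-dimethoxyphenyl N-(propan-2-yl)carbamate | COc1ccc(OC)c(OC(=O)NC(C)C)c1 | intermediate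
20 | 2,5-dimethoxyphenyl N-(tert-butyldimethylsilyl)-N-(propan-2-yl)carbamate | COc1ccc(OC)c(OC(=O)N(C(C)C)[Si](C)(C)C(C)(C)C)c1 | intermediate
21 | 3,6-dimethoxy-2-(trimethylsilyl)phenyl N-(tert-butyldimethylsilyl)-N-(propan-2-yl)carbamate | COc1ccc(OC)c(OC(=O)N(C(C)C)[Si](C)(C)C(C)(C)C)c1[Si](C)(C)C | intermediate
22 | 3,6-dimethoxy-2-(trimethylsilyl)phenyl N-(propan-2-yl)carbamate | COc1ccc(OC)c(OC(=O)NC(C)C)c1[Si](C)(C)C | intermediate
23 | 3,6-dimethoxy-2-(trimethylsilyl)phenol | COc1ccc(OC)c(O)c1[Si](C)(C)C | intermediate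
24 | 3,6-dimethoxy-2-(trimethylsilyl)phenyl trifluoromethanesulfonate | COc1ccc(OC)c(OS(=O)(=O)C(F)(F)F)c1[Si](C)(C)C | intermediate
25 | 4-methoxybenzyl (2R,3S,4R,5E)-3-(tert-butyldimethylsilyloxy)-7-[4-(methoxymethoxy)-5-methyl-2-oxo-2H-pyran-3-yl]-2,4,6-trimethyl-7-oxohept-5-enoate | C/C(=C\[C@@H](C)[C@H](O[Si](C)(C)C(C)(C)C)[C@@H](C)C(=O)OCc1ccc(OC)cc1)C(=O)C2=C(OCOC)C(C)=COC2=O | intermediate
26 | 3,6-dimethoxybenzyne | COC1=CC=C(OC)C#C1 | intermediate
27 | bridged [4+2] adduct of 25 and 26 (benzo-fused 2-oxabicyclo[2.2.2]octadien-3-one; acyl group on one bridgehead, H on the other; both bridgehead epimers) | C/C(=C\[C@@H](C)[C@H](O[Si](C)(C)C(C)(C)C)[C@@H](C)C(=O)OCc1ccc(OC)cc1)C(=O)C23C(=O)OC(C(C)=C2OCOC)c4c(OC)ccc(OC)c34 | intermediate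
28 | 4-methoxybenzyl (2R,3S,4R,5E)-3-(tert-butyldimethylsilyloxy)-7-[5,8-dimethoxy-2-(methoxymethoxy)-3-methylnaphthalen-1-yl]-2,4,6-trimethyl-7-oxohept-5-enoate | C/C(=C\[C@@H](C)[C@H](O[Si](C)(C)C(C)(C)C)[C@@H](C)C(=O)OCc1ccc(OC)cc1)C(=O)c2c(OCOC)c(C)cc3c(OC)ccc(OC)c23 | intermediate
29 | 4-methoxybenzyl (2R,3S,4R,5E)-3-(tert-butyldimethylsilyloxy)-7-[2-(methoxymethoxy)-3-methyl-5,8-dioxo-5,8-dihydronaphthalen-1-yl]-2,4,6-trimethyl-7-oxohept-5-enoate | C/C(=C\[C@@H](C)[C@H](O[Si](C)(C)C(C)(C)C)[C@@H](C)C(=O)OCc1ccc(OC)cc1)C(=O)c2c(OCOC)c(C)cc3c2C(=O)C=CC3=O | intermediate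
30 | (2R,3S,4R,5E)-3-hydroxy-7-(2-hydroxy-3-methyl-5,8-dioxo-5,8-dihydronaphthalen-1-yl)-2,4,6-trimethyl-7-oxohept-5-enoic acid | C/C(=C\[C@@H](C)[C@H](O)[C@@H](C)C(=O)O)C(=O)c1c(O)c(C)cc2c1C(=O)C=CC2=O | intermediate
31 | (2R,3S,4R,5E)-7-(6-azido-2,5,8-trihydroxy-3-methylnaphthalen-1-yl)-3-hydroxy-2,4,6-trimethyl-7-oxohept-5-enoic acid | C/C(=C\[C@@H](C)[C@H](O)[C@@H](C)C(=O)O)C(=O)c1c(O)c(C)cc2c(O)c(N=[N+]=[N-])cc(O)c12 | intermediate
32 | (2R,3S,4R,5E)-7-(6-amino-2-hydroxy-3-methyl-5,8-dioxo-5,8-dihydronaphthalen-1-yl)-3-hydroxy-2,4,6-trimethyl-7-oxohept-5-enoic acid (CNP0236465.1) | C/C(=C\[C@@H](C)[C@H](O)[C@@H](C)C(=O)O)C(=O)c1c(O)c(C)cc2c1C(=O)C=C(N)C2=O | target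

## Step count and least certain steps

Total: 16 steps. Longest linear sequence: 10 steps (steps 1–5, then 12–16). Side branches: steps 6–8 (pyrone) and steps 9–11 (aryne precursor).

**Step 13 (key step).** The cycloaddition may be too slow: the diene terminus C3 is fully substituted and flanked by two carbonyl groups, and each aryne carbon sits beside a methoxy group. The aryne would then be consumed by self-reaction or by ene/[2+2] capture at the enone, and long exposure to fluoride could erode C4′. The fallback takes the acyl group out of the cycloaddition. It sets out from 13, 24 and 9 and returns at 28. O-Alkylation of 13 with MOMCl gives 4-(methoxymethoxy)-5-methyl-2H-pyran-2-one F1, an unhindered and more electron-rich diene. Its cycloaddition with 26 (from 24, CsF) and loss of CO2 gives 1,4-dimethoxy-6-(methoxymethoxy)-7-methylnaphthalene F2. Directed ortho-lithiation of F2 (n-BuLi, TMEDA) should occur at C5, the only free position beside the MOM ether. Addition to the enal 4-methoxybenzyl (2R,3S,4R,5E)-3-(tert-butyldimethylsilyloxy)-2,4,6-trimethyl-7-oxohept-5-enoate F3, made from 9 by Wittig reaction with 2-(triphenylphosphoranylidene)propanal, gives the carbinol F4. Dess–Martin oxidation of F4 gives 28.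

**Step 16.** The site selectivity between C2 and C3 rests on the electronic argument alone. Azide addition to the deactivated phenoxide may also be slow, and the free o-hydroxyaryl enone could close to a chromanone. The fallback fixes the nitrogen position by halogen and uses ipso substitution. It sets out from 28 and returns at 32. Bromination of 28 with N-bromosuccinimide is expected beside the C1 methoxy group, because the C4 methoxy group is crowded out of conjugation by the peri acyl group; this gives the 2-bromo compound F5. Oxidation with (NH4)2Ce(NO3)6 gives bromoquinone F6. NaN3 in DMF displaces bromide to give azidoquinone F7. Staudinger reduction (PPh3, THF/H2O) gives the protected aminoquinone F8, and acidolysis as in step 15 gives 32.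

**Step 12.** The phosphonate anion is strongly stabilised by the pyrone acyl group and hindered, so olefination may stall. The pyrone can meanwhile suffer nucleophilic opening at C6 or loss of the MOM group. The fallback builds the enone before the pyrone is acylated. It sets out from 9 and 13 and returns at 25. Wittig reaction of 9 with allyl 2-(triphenylphosphoranylidene)propanoate gives the E-enoate diester F9. Pd(PPh3)4 and morpholine remove the allyl group to give enoic acid F10. DCC/DMAP acylation of 13 with F10 (O-acylation, then acyl shift to C3) gives acyl pyrone F11, and MOMCl/i-Pr2NEt converts F11 into 25.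

**Step 8.** The enolate of 16 is ambident, so alkylation may stray to the lactone or acyl oxygen, and the vinylogous MOM ester may hydrolyse on handling. The fallback uses Mitsunobu alkylation, which is known to favour O4 of 4-hydroxy-2-pyrones, and a more robust ether. It sets out from 16 and returns at 30. 4-Methoxybenzyl alcohol, PPh3 and diisopropyl azodicarboxylate give the 4-(4-methoxybenzyloxy) pyrone phosphonate F12. Olefination with 9 gives enone F13, cycloaddition with 26 gives naphthalene F14, and oxidation with (NH4)2Ce(NO3)6 gives quinone F15. The acidolysis of step 15 removes both 4-methoxybenzyl groups and the silyl ether to give 30.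

## Further compounds

F1 | step 13 | 4-(methoxymethoxy)-5-methyl-2H-pyran-2-one | COCOC1=CC(=O)OC=C1C
F2 | step 13 | 1,4-dimethoxy-6-(methoxymethoxy)-7-methylnaphthalene | COCOc1cc2c(OC)ccc(OC)c2cc1C
F3 | step 13 | 4-methoxybenzyl (2R,3S,4R,5E)-3-(tert-butyldimethylsilyloxy)-2,4,6-trimethyl-7-oxohept-5-enoate | C/C(=C\[C@@H](C)[C@H](O[Si](C)(C)C(C)(C)C)[C@@H](C)C(=O)OCc1ccc(OC)cc1)C=O
F4 | step 13 | 4-methoxybenzyl (2R,3S,4R,5E)-3-(tert-butyldimethylsilyloxy)-7-[5,8-dimethoxy-2-(methoxymethoxy)-3-methylnaphthalen-1-yl]-7-hydroxy-2,4,6-trimethylhept-5-enoate (both C7 epimers) | C/C(=C\[C@@H](C)[C@H](O[Si](C)(C)C(C)(C)C)[C@@H](C)C(=O)OCc1ccc(OC)cc1)C(O)c2c(OCOC)c(C)cc3c(OC)ccc(OC)c23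
F5 | step 16 | 4-methoxybenzyl (2R,3S,4R,5E)-7-[6-bromo-5,8-dimethoxy-2-(methoxymethoxy)-3-methylnaphthalen-1-yl]-3-(tert-butyldimethylsilyloxy)-2,4,6-trimethyl-7-oxohept-5-enoate | C/C(=C\[C@@H](C)[C@H](O[Si](C)(C)C(C)(C)C)[C@@H](C)C(=O)OCc1ccc(OC)cc1)C(=O)c2c(OCOC)c(C)cc3c(OC)c(Br)cc(OC)c23
F6 | step 16 | 4-methoxybenzyl (2R,3S,4R,5E)-7-[6-bromo-2-(methoxymethoxy)-3-methyl-5,8-dioxo-5,8-dihydronaphthalen-1-yl]-3-(tert-butyldimethylsilyloxy)-2,4,6-trimethyl-7-oxohept-5-enoate | C/C(=C\[C@@H](C)[C@H](O[Si](C)(C)C(C)(C)C)[C@@H](C)C(=O)OCc1ccc(OC)cc1)C(=O)c2c(OCOC)c(C)cc3c2C(=O)C=C(Br)C3=O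
F7 | step 16 | 4-methoxybenzyl (2R,3S,4R,5E)-7-[6-azido-2-(methoxymethoxy)-3-methyl-5,8-dioxo-5,8-dihydronaphthalen-1-yl]-3-(tert-butyldimethylsilyloxy)-2,4,6-trimethyl-7-oxohept-5-enoate | C/C(=C\[C@@H](C)[C@H](O[Si](C)(C)C(C)(C)C)[C@@H](C)C(=O)OCc1ccc(OC)cc1)C(=O)c2c(OCOC)c(C)cc3c2C(=O)C=C(N=[N+]=[N-])C3=O
F8 | step 16 | 4-methoxybenzyl (2R,3S,4R,5E)-7-[6-amino-2-(methoxymethoxy)-3-methyl-5,8-dioxo-5,8-dihydronaphthalen-1-yl]-3-(tert-butyldimethylsilyloxy)-2,4,6-trimethyl-7-oxohept-5-enoate | C/C(=C\[C@@H](C)[C@H](O[Si](C)(C)C(C)(C)C)[C@@H](C)C(=O)OCc1ccc(OC)cc1)C(=O)c2c(OCOC)c(C)cc3c2C(=O)C=C(N)C3=O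
F9 | step 12 | 1-allyl 7-(4-methoxybenzyl) (2E,4R,5S,6R)-5-(tert-butyldimethylsilyloxy)-2,4,6-trimethylhept-2-enedioate | C/C(=C\[C@@H](C)[C@H](O[Si](C)(C)C(C)(C)C)[C@@H](C)C(=O)OCc1ccc(OC)cc1)C(=O)OCC=C
F10 | step 12 | (2E,4R,5S,6R)-5-(tert-butyldimethylsilyloxy)-7-[(4-methoxybenzyl)oxy]-2,4,6-trimethyl-7-oxohept-2-enoic acid | C/C(=C\[C@@H](C)[C@H](O[Si](C)(C)C(C)(C)C)[C@@H](C)C(=O)OCc1ccc(OC)cc1)C(=O)O
F11 | step 12 | 4-methoxybenzyl (2R,3S,4R,5E)-3-(tert-butyldimethylsilyloxy)-7-(4-hydroxy-5-methyl-2-oxo-2H-pyran-3-yl)-2,4,6-trimethyl-7-oxohept-5-enoate | C/C(=C\[C@@H](C)[C@H](O[Si](C)(C)C(C)(C)C)[C@@H](C)C(=O)OCc1ccc(OC)cc1)C(=O)C2=C(O)C(C)=COC2=O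
F12 | step 8 | diethyl {1-[4-(4-methoxybenzyloxy)-5-methyl-2-oxo-2H-pyran-3-yl]-1-oxopropan-2-yl}phosphonate | CCOP(=O)(OCC)C(C)C(=O)C1=C(OCc2ccc(OC)cc2)C(C)=COC1=O
F13 | step 8 | 4-methoxybenzyl (2R,3S,4R,5E)-3-(tert-butyldimethylsilyloxy)-7-[4-(4-methoxybenzyloxy)-5-methyl-2-oxo-2H-pyran-3-yl]-2,4,6-trimethyl-7-oxohept-5-enoate | C/C(=C\[C@@H](C)[C@H](O[Si](C)(C)C(C)(C)C)[C@@H](C)C(=O)OCc1ccc(OC)cc1)C(=O)C2=C(OCc3ccc(OC)cc3)C(C)=COC2=O
F14 | step 8 | 4-methoxybenzyl (2R,3S,4R,5E)-3-(tert-butyldimethylsilyloxy)-7-[5,8-dimethoxy-2-(4-methoxybenzyloxy)-3-methylnaphthalen-1-yl]-2,4,6-trimethyl-7-oxohept-5-enoate | C/C(=C\[C@@H](C)[C@H](O[Si](C)(C)C(C)(C)C)[C@@H](C)C(=O)OCc1ccc(OC)cc1)C(=O)c2c(OCc3ccc(OC)cc3)c(C)cc4c(OC)ccc(OC)c24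
F15 | step 8 | 4-methoxybenzyl (2R,3S,4R,5E)-3-(tert-butyldimethylsilyloxy)-7-[2-(4-methoxybenzyloxy)-3-methyl-5,8-dioxo-5,8-dihydronaphthalen-1-yl]-2,4,6-trimethyl-7-oxohept-5-enoate | C/C(=C\[C@@H](C)[C@H](O[Si](C)(C)C(C)(C)C)[C@@H](C)C(=O)OCc1ccc(OC)cc1)C(=O)c2c(OCc3ccc(OC)cc3)c(C)cc4c2C(=O)C=CC4=O
A1 | alternative 1 | 5-bromo-1,4-dimethoxy-6-(methoxymethoxy)-7-methylnaphthalene | COCOc1c(C)cc2c(OC)ccc(OC)c2c1Br
A2 | alternative 1 | 4-methoxybenzyl (2R,3S,4R,5E)-3-(tert-butyldimethylsilyloxy)-7-[methoxy(methyl)amino]-2,4,6-trimethyl-7-oxohept-5-enoate | C/C(=C\[C@@H](C)[C@H](O[Si](C)(C)C(C)(C)C)[C@@H](C)C(=O)OCc1ccc(OC)cc1)C(=O)N(C)OC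
A3 | alternative 2 | tert-butyl (5-bromo-3,6-dioxocyclohexa-1,4-dien-1-yl)carbamate | O=C1C=C(Br)C(=O)C(NC(=O)OC(C)(C)C)=C1
A4 | alternative 2 | 4-methoxybenzyl (2R,3S,4R,5E)-3-(tert-butyldimethylsilyloxy)-2,4,6,10-tetramethyl-7-oxo-9-(trimethylsilyloxy)undeca-5,8,10-trienoate | C/C(=C\[C@@H](C)[C@H](O[Si](C)(C)C(C)(C)C)[C@@H](C)C(=O)OCc1ccc(OC)cc1)C(=O)C=C(O[Si](C)(C)C)C(C)=C
A5 | alternative 3 | 5,8-dimethoxy-3-methylnaphthalen-2-ol | Cc1cc2c(OC)ccc(OC)c2cc1O
A6 | alternative 3 | (2E,4R,5S,6R)-5-(tert-butyldimethylsilyloxy)-7-[(4-methoxybenzyl)oxy]-2,4,6-trimethyl-7-oxohept-2-enoic acid | C/C(=C\[C@@H](C)[C@H](O[Si](C)(C)C(C)(C)C)[C@@H](C)C(=O)OCc1ccc(OC)cc1)C(=O)O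
A7 | alternative 3 | 1-(5,8-dimethoxy-3-methylnaphthalen-2-yl) 7-(4-methoxybenzyl) (2E,4R,5S,6R)-5-(tert-butyldimethylsilyloxy)-2,4,6-trimethylhept-2-enedioate | C/C(=C\[C@@H](C)[C@H](O[Si](C)(C)C(C)(C)C)[C@@H](C)C(=O)OCc1ccc(OC)cc1)C(=O)Oc2cc3c(OC)ccc(OC)c3cc2C
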